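**Plan**

- Retrosynthesis: the carbamate is taken off, then the ring bond C2–C3 of the cyclohex-4-ene-1,3-diol (ring CH2 to the allylic carbinol carbon) is cut to an open-chain (Z)-allyl carbamate carrying an (S)-2,2-disubstituted oxirane. The alkynyl–CH2 bond (future C5–C6) is then cut to an epoxy tosylate plus propargyl carbamate, and the side chain is cut at its sp3–sp2 bond and at its alkyne.
- Forward: chain first (steps 1–2), asymmetric epoxidation (3), ring arm attached and oxirane moved to the other CH2 (4–7), both alkynes to Z-alkenes (8), the single ring closed by 6-endo oxirane opening (9), carbamate removed (10).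
- Enabling feature: C1 carries both oxygen and the ring CH2 (C2), so C1–O/C2 is a masked terminal oxirane with a strain-loaded electrophilic CH2. C3 bears oxygen and is allylic to C4=C5, so it can be an alpha-oxyallyl carbanion (polarity reversal of a carbonyl-level carbon), and the cis C4=C5 bond holds the two termini within reach.
- Stereochemistry: C1 comes from the Sharpless epoxidation with D-(−)-diethyl tartrate and is carried through unchanged because its C–O bond is never broken. C3 is set in the ring closure, where the configurationally labile lithiated carbamate should be funnelled to the cis isomer. Both Z-alkenes come from one Lindlar semihydrogenation.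

Key step: step 9

Assumption: lithiated primary O-allyl N,N-diisopropylcarbamates are taken to epimerise at the carbanion carbon in Et2O/TMEDA faster than the oxirane is opened, as in their known intermolecular chemistry.

**Route**

Step 1
Reactants: 1 5-phenylpent-1-yne; 2 11-bromoundec-1-ene
Product: 4 (hexadec-15-en-4-yn-1-yl)benzene, via lithium 5-phenylpent-1-ynide 3 (not isolated)
Conditions: n-BuLi, THF, −78 °C; then 2, DMPU, −78 °C to rt
Reagents that add atoms: none
Why: SN2 alkylation of a lithium acetylide by a primary bromide (acetylide alkylation), with DMPU raising the nucleophilicity and the terminal alkene inert.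

Step 2
Reactants: 4 (hexadec-15-en-4-yn-1-yl)benzene; 5 2-bromoprop-2-en-1-ol
Product: 7 2-(16-phenylhexadec-12-yn-1-yl)prop-2-en-1-ol, via B-alkyl-9-borabicyclo[3.3.1]nonane 6 (not isolated)
Conditions: 9-BBN, THF, 0 °C to rt; then 5, PdCl2(dppf) (3 mol%), 3 M aq NaOH, THF, 65 °C
Reagents that add atoms: none
Why: 9-BBN should hydroborate the terminal alkene much faster than the internal alkyne and place boron on the terminal carbon, and the B-alkyl Suzuki–Miyaura coupling with the vinyl bromide then forms the sp3–sp2 bond in the presence of the free hydroxyl.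

Step 3
Reactants: 7 2-(16-phenylhexadec-12-yn-1-yl)prop-2-en-1-ol
Product: 8 [(2R)-2-(16-phenylhexadec-12-yn-1-yl)oxiran-2-yl]methanol
Conditions: Ti(OiPr)4 (10 mol%), D-(−)-diethyl tartrate (12 mol%), t-BuOOH, 4 Å MS, CH2Cl2, −20 °C
Reagents that add atoms: tert-butyl hydroperoxide, CC(C)(C)OO
Why: Katsuki–Sharpless asymmetric epoxidation, in which the titanium–tartrate complex binds the allylic alcohol and delivers oxygen to one face of the 1,1-disubstituted alkene (D-(−)-tartrate should give the R epoxy alcohol), while the isolated alkyne is not oxidised.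

Step 4
Reactants: 8 [(2R)-2-(16-phenylhexadec-12-yn-1-yl)oxiran-2-yl]methanol
Product: 9 [(2S)-2-(16-phenylhexadec-12-yn-1-yl)oxiran-2-yl]methyl 4-methylbenzenesulfonate
Conditions: TsCl, Et3N, DMAP (cat.), CH2Cl2, 0 °C
Reagents that add atoms: 4-methylbenzenesulfonyl chloride, Cc1ccc(cc1)S(Cl)(=O)=O
Why: sulfonylation of the primary alcohol without touching any bond at the stereocentre (the descriptor changes from R to S only because the CIP ranking of the two CH2 groups is exchanged).

Step 5
Reactants: 10 prop-2-yn-1-ol; 11 N,N-diisopropylcarbamoyl chloride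
Product: 12 prop-2-yn-1-yl N,N-diisopropylcarbamate
Conditions: NaH, THF, 0 °C; then 11, THF, reflux
Reagents that add atoms: none
Why: O-carbamoylation of the sodium alkoxide by the carbamoyl chloride gives the three-carbon unit (future C3–C5) that already carries the group needed to direct and stabilise the later lithiation.

Step 6
Reactants: 12 prop-2-yn-1-yl N,N-diisopropylcarbamate; 9 [(2S)-2-(16-phenylhexadec-12-yn-1-yl)oxiran-2-yl]methyl 4-methylbenzenesulfonate
Product: 14 (5S)-5-hydroxy-21-phenyl-5-[(tosyloxy)methyl]henicosa-2,17-diyn-1-yl N,N-diisopropylcarbamate, via lithium acetylide of the propargyl carbamate 13 (not isolated)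
Conditions: 12, n-BuLi, THF, −78 °C; BF3·OEt2, −78 °C; then 9, −78 °C; then H2O
Reagents that add atoms: none
Why: Yamaguchi–Hirao alkynylation, in which the BF3-activated oxirane should be opened by the acetylide at its unsubstituted CH2 in an SN2 process (the neopentyl-type tosylate is far slower and the electron-poor CH2OTs group disfavours ionisation at the quaternary carbon), so the tertiary C–O bond and its configuration are kept.

Step 7
Reactants: 14 (5S)-5-hydroxy-21-phenyl-5-[(tosyloxy)methyl]henicosa-2,17-diyn-1-yl N,N-diisopropylcarbamate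
Product: 15 4-[(2S)-2-(16-phenylhexadec-12-yn-1-yl)oxiran-2-yl]but-2-yn-1-yl N,N-diisopropylcarbamate
Conditions: K2CO3, MeOH, rt
Reagents that add atoms: none
Why: intramolecular Williamson etherification (3-exo-tet), in which the tertiary alkoxide displaces the primary tosylate and so moves the oxirane onto the other CH2 with the quaternary centre unchanged.

Step 8
Reactants: 15 4-[(2S)-2-(16-phenylhexadec-12-yn-1-yl)oxiran-2-yl]but-2-yn-1-yl N,N-diisopropylcarbamate
Product: 16 (2Z)-4-{(2S)-2-[(12Z)-16-phenylhexadec-12-en-1-yl]oxiran-2-yl}but-2-en-1-yl N,N-diisopropylcarbamate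
Conditions: H2 (1 atm, 2 equiv taken up), Pd/CaCO3 poisoned with Pb(OAc)2 (Lindlar catalyst), quinoline, EtOAc, rt
Reagents that add atoms: none
Why: Lindlar semihydrogenation, in which syn addition of hydrogen on the poisoned palladium surface should turn both alkynes into Z-alkenes in one operation while oxirane and carbamate stay intact.

Step 9
Reactants: 16 (2Z)-4-{(2S)-2-[(12Z)-16-phenylhexadec-12-en-1-yl]oxiran-2-yl}but-2-en-1-yl N,N-diisopropylcarbamate
Product: 18 (1S,5S)-5-hydroxy-5-[(12Z)-16-phenylhexadec-12-en-1-yl]cyclohex-2-en-1-yl N,N-diisopropylcarbamate, via alpha-lithiated allyl carbamate 17 (not isolated)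
Conditions: s-BuLi, TMEDA, Et2O (0.02 M), −78 °C; warm slowly to −20 °C; then H2O
Reagents that add atoms: none
Why: Proposed new method: s-BuLi/TMEDA should remove the allylic proton alpha to the carbamate oxygen (carbamate-directed Hoppe lithiation) to give 17, whose carbanion carbon attacks the CH2 terminus of the oxirane in an SN2 opening that releases the ring strain and leaves the tertiary C–O bond, and hence the S centre, untouched; the closest known reaction types are the intramolecular cycloalkylation of lithiated O-allyl carbamates and the Stork epoxynitrile cyclisation. The cyclohexene closes in the 6-endo-tet mode, which should be the only one open because the 5-exo and 3-exo alternatives would require substitution at the fully substituted oxirane carbon and the four-membered alternative cannot reach a collinear geometry. The new carbinol centre is set by dynamic kinetic resolution: the two epimers of 17 interconvert, and in the chair-like transition state the breaking C–O bond must lie anti to the forming C–C bond, which places the oxirane oxygen equatorial and the long chain axial, so the carbamate oxygen should take the pseudo-equatorial position to avoid a 1,3-diaxial clash with the chain, that is cis to the tertiary oxygen (1S,5S). The step needs alpha- over gamma-attack of the ambident allyl anion and CH2 over quaternary-carbon attack, both secured by ring size and by the substitution pattern of the oxirane; the Z geometry of the tether, kept at low temperature, brings the termini together, and high dilution suppresses intermolecular opening.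

Step 10
Reactants: 18 (1S,5S)-5-hydroxy-5-[(12Z)-16-phenylhexadec-12-en-1-yl]cyclohex-2-en-1-yl N,N-diisopropylcarbamate
Product: 19 (1S,3S)-1-[(12Z)-16-phenylhexadec-12-en-1-yl]cyclohex-4-ene-1,3-diol
Conditions: LiAlH4, THF, reflux; then aqueous NaOH work-up
Reagents that add atoms: none
Why: reductive cleavage of the N,N-dialkylcarbamate by hydride attack at its carbonyl (the standard removal of such carbamates), which leaves the C–O bonds at both stereocentres and both alkenes untouched.

**Compound list**

1 | 5-phenylpent-1-yne | C#CCCCc1ccccc1 | starting material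
2 | 11-bromoundec-1-ene | C=CCCCCCCCCCBr | starting material
3 | lithium 5-phenylpent-1-ynide | [Li]C#CCCCc1ccccc1 | intermediate (not isolated)
4 | (hexadec-15-en-4-yn-1-yl)benzene | C=CCCCCCCCCCC#CCCCc1ccccc1 | intermediate
5 | 2-bromoprop-2-en-1-ol | OCC(Br)=C | starting material
6 | 9-(16-phenylhexadec-12-yn-1-yl)-9-borabicyclo[3.3.1]nonane | c1ccccc1CCCC#CCCCCCCCCCCCB2C3CCCC2CCC3 | intermediate (not isolated)
7 | 2-(16-phenylhexadec-12-yn-1-yl)prop-2-en-1-ol | OCC(=C)CCCCCCCCCCCC#CCCCc1ccccc1 | intermediate
8 | [(2R)-2-(16-phenylhexadec-12-yn-1-yl)oxiran-2-yl]methanol | OC[C@]1(CCCCCCCCCCCC#CCCCc2ccccc2)CO1 | intermediate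
9 | [(2S)-2-(16-phenylhexadec-12-yn-1-yl)oxiran-2-yl]methyl 4-methylbenzenesulfonate | Cc1ccc(cc1)S(=O)(=O)OC[C@]2(CCCCCCCCCCCC#CCCCc3ccccc3)CO2 | intermediate
10 | prop-2-yn-1-ol | C#CCO | starting material
11 | N,N-diisopropylcarbamoyl chloride | CC(C)N(C(C)C)C(Cl)=O | starting material
12 | prop-2-yn-1-yl N,N-diisopropylcarbamate | C#CCOC(=O)N(C(C)C)C(C)C | intermediate
13 | lithium acetylide of 12 | [Li]C#CCOC(=O)N(C(C)C)C(C)C | intermediate (not isolated)
14 | (5S)-5-hydroxy-21-phenyl-5-[(tosyloxy)methyl]henicosa-2,17-diyn-1-yl N,N-diisopropylcarbamate | CC(C)N(C(C)C)C(=O)OCC#CC[C@@](O)(CCCCCCCCCCCC#CCCCc1ccccc1)COS(=O)(=O)c1ccc(C)cc1 | intermediate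
15 | 4-[(2S)-2-(16-phenylhexadec-12-yn-1-yl)oxiran-2-yl]but-2-yn-1-yl N,N-diisopropylcarbamate | CC(C)N(C(C)C)C(=O)OCC#CC[C@@]1(CCCCCCCCCCCC#CCCCc2ccccc2)CO1 | intermediate
16 | (2Z)-4-{(2S)-2-[(12Z)-16-phenylhexadec-12-en-1-yl]oxiran-2-yl}but-2-en-1-yl N,N-diisopropylcarbamate | CC(C)N(C(C)C)C(=O)OC/C=C\C[C@@]1(CCCCCCCCCCC/C=C\CCCc2ccccc2)CO1 | intermediate
17 | alpha-lithiated allyl carbamate (C1-lithio derivative of 16, epimers at the lithiated carbon interconverting) | [Li]C(OC(=O)N(C(C)C)C(C)C)/C=C\C[C@@]1(CCCCCCCCCCC/C=C\CCCc2ccccc2)CO1 | intermediate (not isolated)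
18 | (1S,5S)-5-hydroxy-5-[(12Z)-16-phenylhexadec-12-en-1-yl]cyclohex-2-en-1-yl N,N-diisopropylcarbamate | CC(C)N(C(C)C)C(=O)O[C@@H]1C=CC[C@@](O)(CCCCCCCCCCC/C=C\CCCc2ccccc2)C1 | intermediate
19 | (1S,3S)-1-[(12Z)-16-phenylhexadec-12-en-1-yl]cyclohex-4-ene-1,3-diol (cis-diol) | O[C@@H]1C=CC[C@@](O)(CCCCCCCCCCC/C=C\CCCc2ccccc2)C1 | target

**Step count and risks**

Total step count: 10. Longest linear sequence: 9 steps (1, 2, 3, 4, 6, 7, 8, 9, 10, from compounds 1 and 2); step 5 is a one-step side branch.

Steps most likely to fail:

1. Step 9 (proposed new method). The ambident anion may attack through its gamma carbon or at the quaternary oxirane carbon. The base may instead isomerise the oxirane to an allylic alcohol by deprotonating the CH2 between alkene and oxirane. The carbamoyl group may migrate to carbon on warming. The dynamic resolution may also discriminate poorly between the two faces and give the trans isomer.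

   The fallback uses only known reaction types, sets out from tosylate 9 and returns to the route at target 19. Allylmagnesium bromide with catalytic CuI (THF, −30 °C) should open the oxirane of 9 at CH2 to give the but-3-enyl hydroxy tosylate F1, and K2CO3 in MeOH closes it to the but-3-enyl oxirane F2. Vinylmagnesium bromide with catalytic CuI opens F2 at CH2 to the allyl butenyl carbinol F3. Ring-closing metathesis with the first-generation Grubbs catalyst RuCl2(PCy3)2(=CHPh) in CH2Cl2 should then give the cyclohex-3-enol F4 with loss of ethene, leaving the internal alkyne alone. VO(acac)2 with t-BuOOH delivers oxygen syn to the tertiary hydroxyl and gives the cis-epoxy alcohol F5. Sodium benzeneselenolate F6 (from PhSeSePh and NaBH4 in EtOH) should open F5 trans-diaxially at the oxirane carbon remote from the carbinol (Fürst–Plattner opening of the conformer with the chain equatorial and the hydroxyl axial) to give the hydroxy selenide F7. H2O2 oxidises F7 to the selenoxide F8, which should undergo syn-elimination away from the hydroxyl (Sharpless–Lauer sequence) to the alkynyl cis-diol F9. Lindlar semihydrogenation as in step 8 then gives 19. Here the tertiary centre still comes from step 3 and the secondary carbinol from the hydroxyl-directed epoxidation.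

2. Step 6. The Lewis acid may trigger rearrangement of the 2,2-disubstituted oxirane to an aldehyde, or the acetylide may displace the tosylate. The fallback sets out from epoxy alcohol 8 and returns at hydroxy tosylate 14. Acetylide 13 is converted with Et2AlCl into the diethylalkynylalane F10, which should open unprotected 8 at its CH2 under direction by the aluminium alkoxide (toluene, 0 °C) to give the 1,2-diol F11. Selective sulfonylation of the primary hydroxyl (TsCl, Et3N, catalytic Bu2SnO, CH2Cl2) then gives 14, so the sulfonate is never exposed to the Lewis acid.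

3. Step 2. Hydroboration may also take place at the internal alkyne, or the alkylborane may be lost by protodeboronation or beta-hydride elimination during the coupling. The fallback sets out from alkyne 1 and returns at allylic alcohol 7. Lithium acetylide 3 is alkylated with excess 1,10-dibromodecane (THF/DMPU) to give the bromide F12. The C,O-dilithio dianion F13 of 2-methylprop-2-en-1-ol (n-BuLi, TMEDA, Et2O/hexane) is then alkylated at carbon by F12 to give 7, without boron or palladium.

**Further compounds**

F1 | step 9 | (2S)-2-(but-3-en-1-yl)-2-hydroxy-18-phenyloctadec-14-yn-1-yl 4-methylbenzenesulfonate | C=CCC[C@@](O)(CCCCCCCCCCCC#CCCCc1ccccc1)COS(=O)(=O)c1ccc(C)cc1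
F2 | step 9 | (2S)-2-(but-3-en-1-yl)-2-(16-phenylhexadec-12-yn-1-yl)oxirane | C=CCC[C@@]1(CCCCCCCCCCCC#CCCCc2ccccc2)CO1
F3 | step 9 | (5S)-21-phenyl-5-(prop-2-en-1-yl)henicos-1-en-17-yn-5-ol | C=CCC[C@@](O)(CCCCCCCCCCCC#CCCCc1ccccc1)CC=C
F4 | step 9 | (1S)-1-(16-phenylhexadec-12-yn-1-yl)cyclohex-3-en-1-ol | C1CC=CC[C@]1(O)CCCCCCCCCCCC#CCCCc2ccccc2
F5 | step 9 | (1S,3S,6R)-3-(16-phenylhexadec-12-yn-1-yl)-7-oxabicyclo[4.1.0]heptan-3-ol (oxirane cis to hydroxyl) | O[C@]1(CCCCCCCCCCCC#CCCCc2ccccc2)C[C@@H]3O[C@@H]3CC1
F6 | step 9 | sodium benzeneselenolate | [Na+].[Se-]c1ccccc1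
F7 | step 9 | (1S,3S,4S)-1-(16-phenylhexadec-12-yn-1-yl)-4-(phenylselanyl)cyclohexane-1,3-diol | O[C@]1(CCCCCCCCCCCC#CCCCc2ccccc2)C[C@H](O)[C@@H]([Se]c2ccccc2)CC1
F8 | step 9 | (1S,3S,4S)-4-(benzeneseleninyl)-1-(16-phenylhexadec-12-yn-1-yl)cyclohexane-1,3-diol (both configurations at selenium) | O[C@]1(CCCCCCCCCCCC#CCCCc2ccccc2)C[C@H](O)[C@@H]([Se](=O)c2ccccc2)CC1
F9 | step 9 | (1S,3S)-1-(16-phenylhexadec-12-yn-1-yl)cyclohex-4-ene-1,3-diol | O[C@@H]1C=CC[C@@](O)(CCCCCCCCCCCC#CCCCc2ccccc2)C1
F10 | step 6 | diethyl{3-[(diisopropylcarbamoyl)oxy]prop-1-yn-1-yl}aluminium | CC[Al](CC)C#CCOC(=O)N(C(C)C)C(C)C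
F11 | step 6 | (5S)-5-hydroxy-5-(hydroxymethyl)-21-phenylhenicosa-2,17-diyn-1-yl N,N-diisopropylcarbamate | CC(C)N(C(C)C)C(=O)OCC#CC[C@@](O)(CCCCCCCCCCCC#CCCCc1ccccc1)CO
F12 | step 2 | (15-bromopentadec-4-yn-1-yl)benzene | BrCCCCCCCCCCC#CCCCc1ccccc1
F13 | step 2 | C,O-dilithio dianion of 2-methylprop-2-en-1-ol | [Li]CC(=C)CO[Li]
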